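Ring A of alectorialic acid is a 3-formyl-2,4-dihydroxy-6-methylbenzoyl unit. Its C1 carboxyl carbon is esterified by the CH2–O group at C6 of ring B, a 2,4-dihydroxy-3-methylbenzoic acid.
The strategy rests on this feature: without its CHO, ring A is an orsellinate, a folded eight-carbon 3,5,7-trioxooctanoyl chain (C1 = ester carbonyl, C8 = aryl methyl). The ester C(=O)–O bond and the ring A C1–C6 bond can therefore both come, in one operation, from a dioxinone-masked chain and the ring B benzyl alcohol.
Late disconnections: the acid-labile groups of ring B (two MOM ethers, one tert-butyl ester) and the C3–CHO bond of ring A (phenoxide-directed ortho-formylation).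
The masked chain comes from 2,2,6-trimethyl-1,3-dioxin-4-one by two successive acetylations. The ring B alcohol comes from methyl 3,5-dihydroxy-4-methylbenzoate by protection, reduction and ortho-lithiation/alkoxycarbonylation.
Ring order: ring B is bought as an arene, and ring A is built last, on the benzylic oxygen of ring B.

Key step: step 8

Remark: paraformaldehyde is written as its monomer, β-dicarbonyl compounds are drawn in their keto forms, and the target is achiral, so no step has to set configuration.

Step 1
Reactants: 1 2,2,6-trimethyl-4H-1,3-dioxin-4-one; 2 acetyl chloride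
Product: 4 2,2-dimethyl-6-(2-oxopropyl)-4H-1,3-dioxin-4-one (keto-dioxinone), via lithium dienolate 3 (not isolated)
Conditions: 1 (2 equiv), LiN(SiMe3)2 (2 equiv), THF, −78 °C, 1 h; 2 (1 equiv), −78 → −20 °C; 1 M HCl
Reagents that add atoms: acetyl chloride 2, CC(Cl)=O; LiN(SiMe3)2, [Li]N([Si](C)(C)C)[Si](C)(C)C (lithium of 3 only)
Why: Vinylogous Claisen-type C-acylation: the base removes a proton of the 6-methyl group to give the cross-conjugated dienolate 3, which attacks the acid chloride through its terminal carbon, and 2 is kept at half the amount of 3 because the more acidic product quenches a second equivalent of dienolate.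

Step 2
Reactants: 4 keto-dioxinone; 5 N-methoxy-N-methylacetamide
Product: 7 6-(2,4-dioxopentyl)-2,2-dimethyl-4H-1,3-dioxin-4-one (diketo-dioxinone), via dilithio dianion 6 (not isolated)
Conditions: LiN(i-Pr)2 (2.3 equiv), THF, −78 → −40 °C, 1 h; 5 (1.5 equiv), −78 → −20 °C; 1 M HCl, 0 °C
Reagents that add atoms: N-methoxy-N-methylacetamide 5, CON(C)C(C)=O; LiN(i-Pr)2, [Li]N(C(C)C)C(C)C (lithium of 6 only)
Why: Dianion Claisen acylation: the first equivalent of base removes a proton of the doubly activated CH2 and the second a proton of the terminal CH3, the last-formed carbanion of 6 is the most nucleophilic site, and the chelated tetrahedral adduct of the Weinreb amide persists until the acidic quench so that only one acetyl group is transferred.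

Step 3
Reactants: 8 methyl 3,5-dihydroxy-4-methylbenzoate
Product: 9 methyl 3,5-bis(methoxymethoxy)-4-methylbenzoate
Conditions: MOMCl (3 equiv), i-Pr2NEt (4 equiv), CH2Cl2, 0 °C → rt
Reagents that add atoms: chloromethyl methyl ether (MOMCl), COCCl
Why: Williamson-type O-alkylation of both phenols by the reactive α-chloro ether under amine base, which leaves the methyl ester untouched.

Step 4
Reactants: 9 methyl 3,5-bis(methoxymethoxy)-4-methylbenzoate
Product: 10 [3,5-bis(methoxymethoxy)-4-methylphenyl]methanol
Conditions: LiAlH4 (1.2 equiv), THF, 0 °C → rt; H2O, 15% NaOH, H2O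
Reagents that add atoms: none
Why: Hydride reduction of the ester to the primary benzyl alcohol, a reaction to which the MOM acetals are inert.

Step 5
Reactants: 10 [3,5-bis(methoxymethoxy)-4-methylphenyl]methanol
Product: 11 tert-butyl{[3,5-bis(methoxymethoxy)-4-methylbenzyl]oxy}dimethylsilane
Conditions: TBSCl (1.2 equiv), imidazole (2.5 equiv), CH2Cl2, rt
Reagents that add atoms: tert-butyldimethylsilyl chloride (TBSCl), CC(C)(C)[Si](C)(C)Cl
Why: Imidazole-promoted silylation of the only hydroxyl group removes the acidic proton before the organolithium step.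

Step 6
Reactants: 11 tert-butyl{[3,5-bis(methoxymethoxy)-4-methylbenzyl]oxy}dimethylsilane; 12 di-tert-butyl dicarbonate
Product: 14 tert-butyl 6-{[(tert-butyldimethylsilyl)oxy]methyl}-2,4-bis(methoxymethoxy)-3-methylbenzoate, via aryllithium 13 (not isolated)
Conditions: n-BuLi (1.3 equiv), TMEDA (1.3 equiv), Et2O, −20 → 0 °C, 1.5 h; cool to −78 °C, transfer into 12 (2 equiv) in THF, −78 → 0 °C; aq. NH4Cl
Reagents that add atoms: di-tert-butyl dicarbonate 12, CC(C)(C)OC(=O)OC(=O)OC(C)(C)C; n-BuLi, [Li]CCCC (lithium of 13 only)
Why: Directed ortho-metalation followed by alkoxycarbonylation: the OMOM oxygens bind n-BuLi/TMEDA and steer deprotonation to the adjacent ring C–H (the two ring C–H positions are equivalent by symmetry), the weakly polar solvent retards O-to-C silyl migration in 13, and inverse addition to excess 12 gives a tert-butyl ester too hindered for a second addition.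

Step 7
Reactants: 14 tert-butyl 6-{[(tert-butyldimethylsilyl)oxy]methyl}-2,4-bis(methoxymethoxy)-3-methylbenzoate
Product: 15 tert-butyl 6-(hydroxymethyl)-2,4-bis(methoxymethoxy)-3-methylbenzoate (ring B alcohol)
Conditions: Bu4NF (1.5 equiv), AcOH (1.5 equiv), THF, 0 °C; pH 7 buffer, short silica plug, concentration below 25 °C, used the same day
Reagents that add atoms: none
Why: Fluoride-induced desilylation driven by the strong Si–F bond, in which the acetic acid buffer keeps the liberated oxygen protonated so that no alkoxide can attack the neighbouring tert-butyl ester, and to which the MOM ethers are inert.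

Step 8
Reactants: 7 diketo-dioxinone; 15 ring B alcohol
Product: 19 2-(tert-butoxycarbonyl)-3,5-bis(methoxymethoxy)-4-methylbenzyl 2,4-dihydroxy-6-methylbenzoate (protected deformyl depside), via acylketene 16 (not isolated), via trioxooctanoate ester 17 (not isolated), via aldol carbinol 18 (not isolated)
Conditions: 7 (1.0 equiv), 15 (1.1 equiv), PhMe (0.15 M), 110 °C, 1 h; rt, i-PrOH, Cs2CO3 (3 equiv), 3 h; AcOH (10 equiv), rt, 1 h (one flask)
Reagents that add atoms: none
Why: At 110 °C the dioxinone of 7 loses acetone in a retro-hetero-Diels–Alder reaction to give acylketene 16, and the benzylic oxygen of 15 adds to the ketene carbon to form the depside ester C(=O)–O bond of 17. Cs2CO3 then enolizes the chain reversibly, and C2 (between the ester and the C3 ketone) adds to the C7 methyl ketone in a 6-(enolendo)-exo-trig aldol closure that makes the C1–C6 bond of ring A (18); acetic acid completes the loss of water, and tautomerization gives the 2,4-dihydroxy-6-methylbenzoate 19. The closest known reaction type is this same sequence, namely thermolysis of diketo-dioxinones, capture of the acylketene by an alcohol and base-induced aromatization to resorcylate esters, applied here to a new alcohol. The two stereocentres of 18 are transient and are erased on aromatization, so no stereocontrol is needed. The first selectivity needed is O-acylation ahead of closure of 16 to a 4-hydroxy-2-pyrone and ahead of lactonization of 15; it is secured by an unhindered primary alcohol in small excess at high concentration, by the neutral medium and by the poor tert-butoxide leaving group next to the hydroxymethyl group. The second is the C2-to-C7 mode: enolates at the more acidic C4 and C6 can only close four-membered rings or attack the far less electrophilic ester carbonyl, and C8 is the least acidic site, so the reversible aldol equilibria drain through the one adduct that aromatizes irreversibly, while the MOM ethers and the tert-butyl ester tolerate carbonate and acetic acid.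

Step 9
Reactants: 19 protected deformyl depside; 20 formaldehyde (used as paraformaldehyde)
Product: 22 2-(tert-butoxycarbonyl)-3,5-bis(methoxymethoxy)-4-methylbenzyl 3-formyl-2,4-dihydroxy-6-methylbenzoate (protected alectorialic acid), via salicyl alcohol 21 (not isolated)
Conditions: MgCl2 (anhydrous, 4 equiv), Et3N (8 equiv), (CH2O)n (10 equiv), MeCN, 75 °C; cold 1 M HCl wash
Reagents that add atoms: formaldehyde 20 (as paraformaldehyde), C=O
Why: Magnesium-mediated ortho-formylation of phenols (Casnati–Skattebøl reaction): the magnesium phenoxide of ring A binds formaldehyde and delivers it to an ortho carbon to give 21, a second formaldehyde takes up hydride from the magnesium alkoxide of 21 (Oppenauer-type oxidation), C3 should be preferred because it is ortho to both phenoxide oxygens and the aldehyde formed there is chelated on both sides, and ring B cannot react because it has no free phenol.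

Step 10
Reactants: 22 protected alectorialic acid
Product: 23 alectorialic acid (6-{[(3-formyl-2,4-dihydroxy-6-methylbenzoyl)oxy]methyl}-2,4-dihydroxy-3-methylbenzoic acid)
Conditions: TFA/CH2Cl2 (1:4), H2O (20 equiv), 0.02 M, 0 °C → rt; evaporation with toluene below 25 °C
Reagents that add atoms: none
Why: Acidolysis: TFA cleaves the tert-butyl ester by loss of isobutene and hydrolyses both aryl MOM acetals, whereas the depside CH2–O bond should hold because both ring B oxygens are meta to the benzylic carbon and cannot stabilize a cation there, and cold, dilute, short exposure limits attack of the liberated carboxyl group on that carbon and re-condensation of formaldehyde with the phenol rings.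

Compound list
1 | 2,2,6-trimethyl-4H-1,3-dioxin-4-one | CC1=CC(=O)OC(C)(C)O1 | starting material
2 | acetyl chloride | CC(Cl)=O | starting material
3 | lithium dienolate of 1, lithium 2,2-dimethyl-6-methylidene-1,3-dioxin-4-olate (not isolated) | C=C1C=C(O[Li])OC(C)(C)O1 | intermediate
4 | 2,2-dimethyl-6-(2-oxopropyl)-4H-1,3-dioxin-4-one (keto-dioxinone) | CC(=O)CC1=CC(=O)OC(C)(C)O1 | intermediate
5 | N-methoxy-N-methylacetamide | CON(C)C(C)=O | starting material
6 | dilithio dianion of 4 (not isolated) | C=C(O[Li])C=C1C=C(O[Li])OC(C)(C)O1 | intermediate
7 | 6-(2,4-dioxopentyl)-2,2-dimethyl-4H-1,3-dioxin-4-one (diketo-dioxinone) | CC(=O)CC(=O)CC1=CC(=O)OC(C)(C)O1 | intermediate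
8 | methyl 3,5-dihydroxy-4-methylbenzoate | COC(=O)c1cc(O)c(C)c(O)c1 | starting material
9 | methyl 3,5-bis(methoxymethoxy)-4-methylbenzoate | COCOc1cc(C(=O)OC)cc(OCOC)c1C | intermediate
10 | [3,5-bis(methoxymethoxy)-4-methylphenyl]methanol | COCOc1cc(CO)cc(OCOC)c1C | intermediate
11 | tert-butyl{[3,5-bis(methoxymethoxy)-4-methylbenzyl]oxy}dimethylsilane | COCOc1cc(CO[Si](C)(C)C(C)(C)C)cc(OCOC)c1C | intermediate
12 | di-tert-butyl dicarbonate | CC(C)(C)OC(=O)OC(=O)OC(C)(C)C | starting material
13 | 2-lithio derivative of 11, lithium between OMOM and CH2OTBS (not isolated) | COCOc1cc(CO[Si](C)(C)C(C)(C)C)c([Li])c(OCOC)c1C | intermediate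
14 | tert-butyl 6-{[(tert-butyldimethylsilyl)oxy]methyl}-2,4-bis(methoxymethoxy)-3-methylbenzoate | COCOc1cc(CO[Si](C)(C)C(C)(C)C)c(C(=O)OC(C)(C)C)c(OCOC)c1C | intermediate
15 | tert-butyl 6-(hydroxymethyl)-2,4-bis(methoxymethoxy)-3-methylbenzoate (ring B alcohol) | COCOc1cc(CO)c(C(=O)OC(C)(C)C)c(OCOC)c1C | intermediate
16 | 3,5,7-trioxooct-1-en-1-one, the diketo acylketene (not isolated) | CC(=O)CC(=O)CC(=O)C=C=O | intermediate
17 | ring B benzyl 3,5,7-trioxooctanoate (not isolated) | CC(=O)CC(=O)CC(=O)CC(=O)OCc1cc(OCOC)c(C)c(OCOC)c1C(=O)OC(C)(C)C | intermediate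
18 | ring B benzyl 2-hydroxy-2-methyl-4,6-dioxocyclohexane-1-carboxylate, transient mixture of diastereomers (not isolated) | CC1(O)CC(=O)CC(=O)C1C(=O)OCc1cc(OCOC)c(C)c(OCOC)c1C(=O)OC(C)(C)C | intermediate
19 | 2-(tert-butoxycarbonyl)-3,5-bis(methoxymethoxy)-4-methylbenzyl 2,4-dihydroxy-6-methylbenzoate | Cc1cc(O)cc(O)c1C(=O)OCc1cc(OCOC)c(C)c(OCOC)c1C(=O)OC(C)(C)C | intermediate
20 | formaldehyde (used as paraformaldehyde) | C=O | starting material
21 | 3-(hydroxymethyl) derivative of 19, present as its magnesium salt (not isolated) | Cc1cc(O)c(CO)c(O)c1C(=O)OCc1cc(OCOC)c(C)c(OCOC)c1C(=O)OC(C)(C)C | intermediate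
22 | 2-(tert-butoxycarbonyl)-3,5-bis(methoxymethoxy)-4-methylbenzyl 3-formyl-2,4-dihydroxy-6-methylbenzoate | Cc1cc(O)c(C=O)c(O)c1C(=O)OCc1cc(OCOC)c(C)c(OCOC)c1C(=O)OC(C)(C)C | intermediate
23 | alectorialic acid | Cc1cc(O)c(C=O)c(O)c1C(=O)OCc1cc(O)c(C)c(O)c1C(=O)O | target

Total step count: 10
Longest linear sequence: 8 steps (steps 3 to 10, from 8)

Steps most likely to fail

Step 9. The free 4-hydroxyl can deliver formaldehyde to either of its neighbours, so the formylation may be shared between C3 and C5 of ring A. The fallback replaces innate preference by a blocking group. Setting out from 19, the non-chelated and more acidic 4-hydroxyl is capped selectively (MOMCl 1.05 equiv, i-Pr2NEt, CH2Cl2, 0 °C). The 2-hydroxyl is hydrogen-bonded to the ester carbonyl and stays free, which gives the 4-O-MOM depside F1. The only phenoxide of F1 sits at C2 and its only open ortho carbon is C3. MgCl2/Et3N/paraformaldehyde can therefore only lead, through the transient 3-hydroxymethyl 4-O-MOM depside F2, to the 3-formyl 4-O-MOM depside F3. TFA/CH2Cl2/H2O as in step 10 then removes three MOM groups and the tert-butyl ester, and the route is rejoined at 23.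

Step 8. Thermal lactonization of the hydroxy ester or self-closure of the acylketene may consume the partners before they meet, or the aldol/dehydration sequence may stop short of the arene. The fallback buys ring A and makes the ester by substitution at the benzylic carbon at room temperature. Setting out from 15, a Mitsunobu esterification is run with bought orsellinic acid F4, DIAD and P(3-ClC6H4)3 in toluene at 0 °C → rt. The carboxylic acid is by far the most acidic partner, so it is alkylated and the phenols are not. Crowding around the carboxyl group does not matter because the bond forms by SN2 attack at the primary benzylic carbon. The route is rejoined at 19.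

Step 6. Metalation may stray to the 4-methyl group flanked by two OMOM groups or to the benzylic CH2. The ortho-lithiated silyl ether may also suffer O-to-C silyl migration at the temperature that deprotonation needs. The fallback fixes the site by electrophilic halogenation and generates the carbanion cold. Setting out from 11, NBS (1.0 equiv, MeCN, 0 °C, dark) brominates one of the two equivalent, strongly activated ring positions to give the aryl bromide F5. Bromine–lithium exchange (n-BuLi, THF, −78 °C) gives the same aryllithium 13 within minutes, and the quench with 12 at −78 °C rejoins the route at 14.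

Further compounds
F1 | step 9 | 2-(tert-butoxycarbonyl)-3,5-bis(methoxymethoxy)-4-methylbenzyl 2-hydroxy-4-(methoxymethoxy)-6-methylbenzoate | Cc1cc(OCOC)cc(O)c1C(=O)OCc1cc(OCOC)c(C)c(OCOC)c1C(=O)OC(C)(C)C
F2 | step 9 | 3-(hydroxymethyl) derivative of F1 (not isolated) | Cc1cc(OCOC)c(CO)c(O)c1C(=O)OCc1cc(OCOC)c(C)c(OCOC)c1C(=O)OC(C)(C)C
F3 | step 9 | 2-(tert-butoxycarbonyl)-3,5-bis(methoxymethoxy)-4-methylbenzyl 3-formyl-2-hydroxy-4-(methoxymethoxy)-6-methylbenzoate | Cc1cc(OCOC)c(C=O)c(O)c1C(=O)OCc1cc(OCOC)c(C)c(OCOC)c1C(=O)OC(C)(C)C
F4 | step 8 | orsellinic acid, 2,4-dihydroxy-6-methylbenzoic acid (bought for the fallback) | Cc1cc(O)cc(O)c1C(=O)O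
F5 | step 6 | {[2-bromo-3,5-bis(methoxymethoxy)-4-methylbenzyl]oxy}(tert-butyl)dimethylsilane | COCOc1cc(CO[Si](C)(C)C(C)(C)C)c(Br)c(OCOC)c1C
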